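Whatever the vessel, the same X and E go in and each is counted as the X in it, so the set-ups differ in how that charge is shared out, not in its size.

the same everywhere: L 0.200 mM

| run | X | E | time | remark |
|---|---|---|---|---|
| north | 0.20 mM | 0.0500 mM | 2.0 min | a closed flask charged with all of it at once and left for 2.0 min |
| south-west | 0.20 mM | 0.0500 mM |  | one stirred flow tank at steady state, fed with the mixture as stated, mean residence time 2.0 min |
| north-east | 0.20 mM | 0.0500 mM (fed, over 1.60 min) | 2.0 min | all but E at the start; E goes in evenly over 1.60 min, the run ends at 2.0 min |
| north-west | 0.20 mM (fed, over 1.60 min) | 0.0500 mM | 2.0 min | all but X at the start; X goes in evenly over 1.60 min, the run ends at 2.0 min |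

    X ⇌ E (K1 = 0.033, k1 = 0.15 /s)
    X → Z (k2 = 0.28 /s)
    E → J (k3 = 4.0 /s)
    Z ⇌ J (K4 = 0.76, k4 = 0.0020 /s)
    2 X → X2 (k5 = 530 /M/s)
    E + L → E.L (k6 = 670 /M/s)

- in percentages every species weighs as the X in it: one X2 counts as two
- a step written with two of one species runs at k times the square of its concentration and takes two of it each time
- the stated concentrations are those of everything mixed, before any reaction; amounts are the same in each set-up
- the feed brings no volume worth counting
- run time (north): 2.0 min

- the set-up with the highest amount of Z at the outlet or at the end, in percent of the X and E together put in ("none" if the first two lie within 2 percentage points) (north / south-west / north-east / north-west / none)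
- amount of Z at the outlet or at the end, in percent of the X and E together put in, north
- amount of Z at the outlet or at the end, in percent of the X and E together put in, south-west
- amount of Z at the outlet or at the end, in percent of the X and E together put in, north-east
- amount of Z at the outlet or at the end, in percent of the X and E together put in, north-west

Read the recipes for one thing: the level of [X] each vessel holds. X goes to Z at a rate in [X], but to X2 at a rate in [X] squared.

First deal with E, which leaves much faster than it forms. Of each E, 52.4 % returns to X, so X has a net first-order loss of 0.351 /s, and 0.28 /s of that gives Z.

Now set the zero of your scale at the even-split level, the [X] at which X is lost equally to the first-order ways and to X2: 0.332 mM. Above it X2 takes the larger share, and below it the smaller.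

Start with north. Its [X] begins at 0.20 mM, not far below the level, and the E that returns raises the effective start to 0.226 mM. Integrating both losses gives Z formed as the Z part of the first-order loss, times the level, times ln of one plus start over level. That is 0.137 mM, or 55.0 % of the charge. Z then drifts slowly toward J, with a relaxation half-life of 2.49 min, longer than the run.

North-east starts at the same [X], so you expect it close to north, with a small gain from the late E.

South-west, with X2 left aside, holds about 0.00524 mM, and north-west holds about feed over loss, 0.00593 mM. Both lie far below the level, so the loss to X2 counts for little and Z formed tends to the Z part of the first-order loss times the effective start, 72.1 % of the charge before drift.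

Now set those two against each other. Z in the tank is on average 2.0 min old, while in north-west it is about 1.20 min old, so you bet on north-west.

The forecast gives 50.4 %, 64 %, 52.8 % and 66.8 % for north, south-west, north-east and north-west, picks north-west, and says “late formation limits the loss to J”.

The simulation gives 50.7 %, 64.0 %, 52.9 % and 66.9 % in that order, so the best is north-west.

The largest single effect in the gap between north and north-west is the step to X2: take it away and north-west's lead shrinks from 16 percentage points to 2.8 points. The reading of peak [X] in north-west, 0.0233 mM, stays far under the even-split level, and X2 there ends at 1.89 % against 21.2 % in north. A neighbour of north charged with 0.50 mM of X starts above that level. The formula used for north gives it 45.7 % of Z before drift, and that flask ends at 41.3 % of Z with 38.1 % as X2.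

The constants used here were drawn at random within sensible limits; no experiment stands behind them.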